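The diaryl ether is not made by C–O coupling: ring B is assembled de novo on an oxygen that ring A already carries. The feature exploited is the run of three adjacent substituted carbons in ring B, C6' (CH2OH), C1' (ether oxygen) and C2' (OH). They correspond to the ester-bearing C3 of a 5-methyl-2-pyrone-3-carboxylate and to the oxygen- and boron-substituted carbons of an alkyne. In one thermal operation a [4+2] cycloaddition and loss of CO2 form C1'–C6' and C2'–C3' and deliver ring B as a benzene with boron marking C2'. The precursor is the pinacol boronate of the aryl ynol ether derived from MOM-protected 4-prenylresorcinol (ring A).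

Key step: step 9

Assumption (locants and mapping): ring A is the benzoic acid ring with C1 (CO2H), C2 (OH), C3 (prenyl = 3-methylbut-2-en-1-yl) and C6 (ether oxygen); ring B has C1' (ether oxygen), C2' (OH), C4' (CH3) and C6' (CH2OH); the target has no stereocentre; pyrone C3, C4, C5 and C6 become C6', C5', C4' and C3', so the 5-methylpyrone places CH3 at C4', para to the ether oxygen.

Step 1
Reactants: 1 4-bromoresorcinol (4-bromobenzene-1,3-diol)
Product: 2 2-bromo-5-(triisopropylsilyloxy)phenol
Conditions: i-Pr3SiCl (1.05 equiv), imidazole, CH2Cl2, −20 → 0 °C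
Reagents that add atoms: triisopropylsilyl chloride, CC(C)[Si](Cl)(C(C)C)C(C)C
Why: Imidazole-promoted O-silylation should take place at the unhindered hydroxyl para to bromine, because the hydroxyl next to bromine is shielded and less nucleophilic and the silyl chloride is bulky.

Step 2
Reactants: 2 2-bromo-5-(triisopropylsilyloxy)phenol
Product: 3 [4-bromo-3-(methoxymethoxy)phenoxy]triisopropylsilane
Conditions: MOMCl, i-Pr2NEt, CH2Cl2, 0 °C → rt
Reagents that add atoms: chloromethyl methyl ether, COCCl
Why: Williamson-type O-alkylation of the remaining ortho-bromophenol with the reactive chloromethyl ether and a hindered amine base is routine, and the bulky aryl silyl ether does not migrate under these non-nucleophilic conditions.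

Step 3
Reactants: 3 [4-bromo-3-(methoxymethoxy)phenoxy]triisopropylsilane; 4 prenyl bromide (1-bromo-3-methylbut-2-ene)
Product: 6 [3-(methoxymethoxy)-4-(3-methylbut-2-en-1-yl)phenoxy]triisopropylsilane, via aryllithium 5 (not isolated)
Conditions: n-BuLi, THF, −78 °C; CuBr·SMe2 (10 mol %), 4, −78 → 0 °C
Reagents that add atoms: none
Why: Bromine–lithium exchange gives aryllithium 5, held by the ortho OMOM oxygen, and copper-catalysed allylic substitution at the unhindered primary carbon of 4 should give the linear prenyl arene and not the 1,1-dimethylallyl isomer.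

Step 4
Reactants: 6 [3-(methoxymethoxy)-4-(3-methylbut-2-en-1-yl)phenoxy]triisopropylsilane
Product: 7 3-(methoxymethoxy)-4-(3-methylbut-2-en-1-yl)phenol
Conditions: Bu4NF, THF, 0 °C; aq. NH4Cl
Reagents that add atoms: none
Why: Fluoride-induced cleavage of the aryl silyl ether (desilylation) frees the phenol para to the prenyl group, while the MOM acetal and the alkene are inert to fluoride.

Step 5
Reactants: 7 3-(methoxymethoxy)-4-(3-methylbut-2-en-1-yl)phenol; 8 trichloroethylene
Product: 10 4-{[(E)-1,2-dichloroethenyl]oxy}-2-(methoxymethoxy)-1-(3-methylbut-2-en-1-yl)benzene, via dichloroacetylene 9 (not isolated)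
Conditions: K2CO3, DMF, 70 °C
Reagents that add atoms: none
Why: Base-mediated loss of HCl from 8 gives dichloroacetylene 9, to which the phenoxide adds anti, so that protonation gives the (E)-1,2-dichlorovinyl ether, a general O-vinylation of phenols.

Step 6
Reactants: 10 4-{[(E)-1,2-dichloroethenyl]oxy}-2-(methoxymethoxy)-1-(3-methylbut-2-en-1-yl)benzene
Product: 14 2-{[3-(methoxymethoxy)-4-(3-methylbut-2-en-1-yl)phenoxy]ethynyl}-4,4,5,5-tetramethyl-1,3,2-dioxaborolane, via chloroalkyne 11 (not isolated), via lithium acetylide 12 (not isolated), via borate complex 13 (not isolated)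
Conditions: n-BuLi (2.2 equiv), Et2O, −78 → −40 °C; i-PrOBpin, −78 °C; HCl in Et2O (1.0 equiv), −78 °C → rt
Reagents that add atoms: 2-isopropoxy-4,4,5,5-tetramethyl-1,3,2-dioxaborolane, CC(C)OB1OC(C)(C)C(C)(C)O1
Why: Dehydrochlorination of 10 to chloroalkyne 11 and chlorine–lithium exchange give the lithium aryloxyacetylide 12, which adds to the isopropoxyboronate to form borate 13, and stoichiometric anhydrous HCl at low temperature collapses 13 to the alkynyl pinacol boronate (standard acetylide borylation); the moisture-sensitive product is filtered from lithium chloride under argon, concentrated and used crude.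

Step 7
Reactants: 15 dimethyl malonate; 16 (E)-3-(dimethylamino)-2-methylprop-2-enal
Product: 18 dimethyl 2-[(E)-3-(dimethylamino)-2-methylprop-2-en-1-ylidene]malonate, via iminium salt 17 (not isolated)
Conditions: 16, Me2SO4, 70 °C, neat; then 15, NaOMe, MeOH, 0 °C → rt
Reagents that add atoms: none
Why: O-Methylation turns the unreactive vinylogous formamide 16 into the alkoxy-iminium salt 17, which the malonate anion attacks with loss of methanol in a Knoevenagel-type condensation; attack at either end of the symmetric three-carbon unit would lead to the same pyrone in step 8.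

Step 8
Reactants: 18 dimethyl 2-[(E)-3-(dimethylamino)-2-methylprop-2-en-1-ylidene]malonate
Product: 19 methyl 5-methyl-2-oxo-2H-pyran-3-carboxylate
Conditions: HCO2H/H2O (9:1), 80 °C
Reagents that add atoms: water, O
Why: Acid hydrolysis of the enamine gives an enol/aldehyde that can adopt the Z geometry and lactonise onto one ester with loss of methanol, the established cyclisation of 3-heteroatom-substituted allylidenemalonates to 2-pyrone-3-carboxylates.

Step 9
Reactants: 14 2-{[3-(methoxymethoxy)-4-(3-methylbut-2-en-1-yl)phenoxy]ethynyl}-4,4,5,5-tetramethyl-1,3,2-dioxaborolane; 19 methyl 5-methyl-2-oxo-2H-pyran-3-carboxylate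
Product: 21 methyl 2-[3-(methoxymethoxy)-4-(3-methylbut-2-en-1-yl)phenoxy]-5-methyl-3-(4,4,5,5-tetramethyl-1,3,2-dioxaborolan-2-yl)benzoate, via bridged lactone 20 (not isolated)
Conditions: 19 (1.3 equiv), toluene, 110 °C, sealed tube, argon (o-xylene, 140 °C if slow)
Reagents that add atoms: none
Why: The electron-poor 2-pyrone 19 acts as the 4π component (C3=C4–C5=C6) and the donor-substituted alkyne 14 as the 2π component in an inverse-electron-demand Diels–Alder reaction that gives the bridged lactone 20, which then loses CO2 in a retro-[4+2] step. Both halves are known reaction types, namely the cycloaddition–decarboxylation of 2-pyrone-3-carboxylates with ynol ethers, ynamines and ketene acetals, and the 2-pyrone route from alkynyl pinacol boronates to aryl boronates. Ring B is closed by an intermolecular [4+2] cycloaddition (pyrone C3 to the oxygen-bearing alkyne carbon, pyrone C6 to the boron-bearing alkyne carbon) and becomes aromatic on CO2 extrusion. The two bridgehead stereocentres of 20 form as a racemate and vanish on aromatisation, so no stereocentre has to be controlled. The only selectivity needed is the orientation of the addends: the aryloxy oxygen makes the boron-bearing carbon the nucleophilic alkyne terminus and the weakly π-accepting boryl group polarises the triple bond in the same sense, so this carbon should bond to the electrophilic pyrone C6 and the oxygen-bearing carbon to C3, which puts the ether oxygen next to the ester carbon as in the ortho-alkoxybenzoates formed from ketene acetals. The trisubstituted prenyl alkene is a far poorer partner for the pyrone than the ynol ether, and an aryl ynol ether has no β-hydrogen through which it could fragment to a ketene on heating.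

Step 10
Reactants: 21 methyl 2-[3-(methoxymethoxy)-4-(3-methylbut-2-en-1-yl)phenoxy]-5-methyl-3-(4,4,5,5-tetramethyl-1,3,2-dioxaborolan-2-yl)benzoate
Product: 22 methyl 3-hydroxy-2-[3-(methoxymethoxy)-4-(3-methylbut-2-en-1-yl)phenoxy]-5-methylbenzoate
Conditions: NaBO3·4H2O, THF/H2O, rt
Reagents that add atoms: sodium perborate tetrahydrate (NaBO3·4H2O), O.O.O.O.O.O.[Na+].[Na+].O[B-]1(O)OO[B-](O)(O)OO1
Why: Perborate is a mild hydroperoxide source that oxidises the aryl C–B bond by boronate formation and 1,2-aryl shift (ipso-hydroxylation) near neutral pH, which spares the prenyl alkene, the methyl ester and the MOM acetal.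

Step 11
Reactants: 22 methyl 3-hydroxy-2-[3-(methoxymethoxy)-4-(3-methylbut-2-en-1-yl)phenoxy]-5-methylbenzoate
Product: 23 3-(hydroxymethyl)-2-[3-(methoxymethoxy)-4-(3-methylbut-2-en-1-yl)phenoxy]-5-methylphenol
Conditions: LiAlH4, THF, 0 °C; aq. work-up
Reagents that add atoms: none
Why: Hydride reduction of the methyl benzoate to the benzylic alcohol with LiAlH4 tolerates the phenoxide, the acetal and the isolated alkene.

Step 12
Reactants: 23 3-(hydroxymethyl)-2-[3-(methoxymethoxy)-4-(3-methylbut-2-en-1-yl)phenoxy]-5-methylphenol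
Product: 24 tert-butyl{[3-(tert-butyldimethylsilyloxy)-2-[3-(methoxymethoxy)-4-(3-methylbut-2-en-1-yl)phenoxy]-5-methylbenzyl]oxy}dimethylsilane
Conditions: t-BuMe2SiCl (2.5 equiv), imidazole, DMF, rt
Reagents that add atoms: tert-butyldimethylsilyl chloride, CC(C)(C)[Si](C)(C)Cl
Why: Imidazole-promoted silylation protects the phenol and the primary alcohol in one operation, and silyl ethers, unlike a second acetal on ring B, do not direct lithiation toward ring B in the next step.

Step 13
Reactants: 24 tert-butyl{[3-(tert-butyldimethylsilyloxy)-2-[3-(methoxymethoxy)-4-(3-methylbut-2-en-1-yl)phenoxy]-5-methylbenzyl]oxy}dimethylsilane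
Product: 26 6-{2-(tert-butyldimethylsilyloxy)-6-[(tert-butyldimethylsilyloxy)methyl]-4-methylphenoxy}-2-(methoxymethoxy)-3-(3-methylbut-2-en-1-yl)benzoic acid, via aryllithium 25 (not isolated)
Conditions: n-BuLi, TMEDA, THF, −78 → −20 °C; CO2, −78 °C → rt; dilute aq. HCl to pH 3–4, 0 °C
Reagents that add atoms: carbon dioxide, O=C=O
Why: Directed ortho-metalation should occur at ring A C1, the only position flanked by two oxygen substituents (the lithium-chelating OMOM and the aryloxy oxygen), and aryllithium 25 is trapped by CO2 as the carboxylate (lithiation–carboxylation).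

Step 14
Reactants: 26 6-{2-(tert-butyldimethylsilyloxy)-6-[(tert-butyldimethylsilyloxy)methyl]-4-methylphenoxy}-2-(methoxymethoxy)-3-(3-methylbut-2-en-1-yl)benzoic acid
Product: 28 2-hydroxy-6-[2-hydroxy-6-(hydroxymethyl)-4-methylphenoxy]-3-(3-methylbut-2-en-1-yl)benzoic acid (CNP0140656.0), via desilylated acid 27 (not isolated)
Conditions: Bu4NF, THF, rt; then aq. HCl (3 M), i-PrOH, rt
Reagents that add atoms: none
Why: Fluoride removes both silyl ethers without acid, and dilute aqueous acid at room temperature then hydrolyses the MOM acetal, which the neighbouring carboxylic acid activates, under conditions too mild to cyclise the ortho-prenyl phenol to a chroman (sequential desilylation and acetal hydrolysis).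

Compound list
1 | 4-bromoresorcinol (4-bromobenzene-1,3-diol) | Oc1ccc(Br)c(O)c1 | starting material
2 | 2-bromo-5-(triisopropylsilyloxy)phenol | Oc1cc(O[Si](C(C)C)(C(C)C)C(C)C)ccc1Br | intermediate
3 | [4-bromo-3-(methoxymethoxy)phenoxy]triisopropylsilane | COCOc1cc(O[Si](C(C)C)(C(C)C)C(C)C)ccc1Br | intermediate
4 | prenyl bromide (1-bromo-3-methylbut-2-ene) | CC(C)=CCBr | starting material
5 | [2-(methoxymethoxy)-4-(triisopropylsilyloxy)phenyl]lithium | COCOc1cc(O[Si](C(C)C)(C(C)C)C(C)C)ccc1[Li] | intermediate (not isolated)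
6 | [3-(methoxymethoxy)-4-(3-methylbut-2-en-1-yl)phenoxy]triisopropylsilane | COCOc1cc(O[Si](C(C)C)(C(C)C)C(C)C)ccc1CC=C(C)C | intermediate
7 | 3-(methoxymethoxy)-4-(3-methylbut-2-en-1-yl)phenol | COCOc1cc(O)ccc1CC=C(C)C | intermediate
8 | trichloroethylene (1,1,2-trichloroethene) | ClC=C(Cl)Cl | starting material
9 | dichloroacetylene | ClC#CCl | intermediate (not isolated)
10 | 4-{[(E)-1,2-dichloroethenyl]oxy}-2-(methoxymethoxy)-1-(3-methylbut-2-en-1-yl)benzene | COCOc1cc(O/C(Cl)=C\Cl)ccc1CC=C(C)C | intermediate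
11 | 4-[(chloroethynyl)oxy]-2-(methoxymethoxy)-1-(3-methylbut-2-en-1-yl)benzene | COCOc1cc(OC#CCl)ccc1CC=C(C)C | intermediate (not isolated)
12 | lithium [3-(methoxymethoxy)-4-(3-methylbut-2-en-1-yl)phenoxy]acetylide | COCOc1cc(OC#C[Li])ccc1CC=C(C)C | intermediate (not isolated)
13 | lithium isopropoxy(pinacolato){[3-(methoxymethoxy)-4-(3-methylbut-2-en-1-yl)phenoxy]ethynyl}borate | [Li+].COCOc1cc(OC#C[B-]2(OC(C)C)OC(C)(C)C(C)(C)O2)ccc1CC=C(C)C | intermediate (not isolated)
14 | 2-{[3-(methoxymethoxy)-4-(3-methylbut-2-en-1-yl)phenoxy]ethynyl}-4,4,5,5-tetramethyl-1,3,2-dioxaborolane | CC(C)=CCc1ccc(OC#CB2OC(C)(C)C(C)(C)O2)cc1OCOC | intermediate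
15 | dimethyl malonate | COC(=O)CC(=O)OC | starting material
16 | (E)-3-(dimethylamino)-2-methylprop-2-enal | CN(C)/C=C(C)/C=O | starting material
17 | (3-methoxy-2-methylprop-2-en-1-ylidene)dimethylammonium methyl sulfate (delocalised cation, alkene geometry not defined) | COC=C(C)C=[N+](C)C.COS(=O)(=O)[O-] | intermediate (not isolated)
18 | dimethyl 2-[(E)-3-(dimethylamino)-2-methylprop-2-en-1-ylidene]malonate | CN(C)/C=C(C)/C=C(C(=O)OC)C(=O)OC | intermediate
19 | methyl 5-methyl-2-oxo-2H-pyran-3-carboxylate | COC(=O)C1=CC(C)=COC1=O | intermediate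
20 | methyl 5-[3-(methoxymethoxy)-4-(3-methylbut-2-en-1-yl)phenoxy]-7-methyl-3-oxo-6-(4,4,5,5-tetramethyl-1,3,2-dioxaborolan-2-yl)-2-oxabicyclo[2.2.2]octa-5,7-diene-4-carboxylate (racemic) | COC(=O)C12C=C(C)C(OC1=O)C(B3OC(C)(C)C(C)(C)O3)=C2Oc1ccc(CC=C(C)C)c(OCOC)c1 | intermediate (not isolated)
21 | methyl 2-[3-(methoxymethoxy)-4-(3-methylbut-2-en-1-yl)phenoxy]-5-methyl-3-(4,4,5,5-tetramethyl-1,3,2-dioxaborolan-2-yl)benzoate | COC(=O)c1cc(C)cc(B2OC(C)(C)C(C)(C)O2)c1Oc1ccc(CC=C(C)C)c(OCOC)c1 | intermediate
22 | methyl 3-hydroxy-2-[3-(methoxymethoxy)-4-(3-methylbut-2-en-1-yl)phenoxy]-5-methylbenzoate | COC(=O)c1cc(C)cc(O)c1Oc1ccc(CC=C(C)C)c(OCOC)c1 | intermediate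
23 | 3-(hydroxymethyl)-2-[3-(methoxymethoxy)-4-(3-methylbut-2-en-1-yl)phenoxy]-5-methylphenol | OCc1cc(C)cc(O)c1Oc1ccc(CC=C(C)C)c(OCOC)c1 | intermediate
24 | tert-butyl{[3-(tert-butyldimethylsilyloxy)-2-[3-(methoxymethoxy)-4-(3-methylbut-2-en-1-yl)phenoxy]-5-methylbenzyl]oxy}dimethylsilane | CC(C)=CCc1ccc(Oc2c(O[Si](C)(C)C(C)(C)C)cc(C)cc2CO[Si](C)(C)C(C)(C)C)cc1OCOC | intermediate
25 | ring A C1 aryllithium of 24 (lithium between OMOM and the aryloxy oxygen) | CC(C)=CCc1ccc(Oc2c(O[Si](C)(C)C(C)(C)C)cc(C)cc2CO[Si](C)(C)C(C)(C)C)c([Li])c1OCOC | intermediate (not isolated)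
26 | 6-{2-(tert-butyldimethylsilyloxy)-6-[(tert-butyldimethylsilyloxy)methyl]-4-methylphenoxy}-2-(methoxymethoxy)-3-(3-methylbut-2-en-1-yl)benzoic acid | CC(C)=CCc1ccc(Oc2c(O[Si](C)(C)C(C)(C)C)cc(C)cc2CO[Si](C)(C)C(C)(C)C)c(C(=O)O)c1OCOC | intermediate
27 | 6-[2-hydroxy-6-(hydroxymethyl)-4-methylphenoxy]-2-(methoxymethoxy)-3-(3-methylbut-2-en-1-yl)benzoic acid | CC(C)=CCc1ccc(Oc2c(O)cc(C)cc2CO)c(C(=O)O)c1OCOC | intermediate (not isolated)
28 | 2-hydroxy-6-[2-hydroxy-6-(hydroxymethyl)-4-methylphenoxy]-3-(3-methylbut-2-en-1-yl)benzoic acid (CNP0140656.0) | CC(C)=CCc1ccc(Oc2c(O)cc(C)cc2CO)c(C(=O)O)c1O | target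

Total step count: 14 (steps 1–6 alkyne, steps 7–8 pyrone, step 9 key step, steps 10–14 end game).
Longest linear sequence: 12 steps (steps 1–6 and 9–14).

Steps most likely to fail

1. Step 9 (key cycloaddition). The ynol ether boronate may be lost to protodeboronation or oligomerisation faster than it adds to the pyrone, or the pyrone may add to the prenyl alkene. The fallback sets out from phenol 7 and comes back at 21, and makes the diaryl ether by substitution instead of cycloaddition. Purchased 3-bromo-2-fluoro-5-methylbenzoic acid is esterified (MeOH, H2SO4 cat., reflux) to methyl 3-bromo-2-fluoro-5-methylbenzoate F1. Its fluoride, activated by the ortho ester and the flanking bromine, should be displaced by the phenoxide of 7 (Cs2CO3, DMSO, 100 °C; nucleophilic aromatic substitution). This gives methyl 3-bromo-2-[3-(methoxymethoxy)-4-(3-methylbut-2-en-1-yl)phenoxy]-5-methylbenzoate F2. Miyaura borylation (B2pin2, PdCl2(dppf), KOAc, dioxane, 90 °C) then converts the bromide into boronate 21.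

2. Step 6 (alkynyl boronate). The carbon–boron bond of the push–pull alkyne may be cleaved, or the ynol ether hydrated, during the acid quench and isolation. The fallback sets out from 10 and comes back at 21, and carries tin instead of boron through the cycloaddition. Acetylide 12, made as in step 6, is quenched with Bu3SnCl to give tributyl{[3-(methoxymethoxy)-4-(3-methylbut-2-en-1-yl)phenoxy]ethynyl}stannane F3, a member of a robust class of stannyl ynol ethers that can be chromatographed. Heating F3 with pyrone 19 in toluene should give, through the stannylated bridged lactone F4 (not isolated), methyl 2-[3-(methoxymethoxy)-4-(3-methylbut-2-en-1-yl)phenoxy]-5-methyl-3-(tributylstannyl)benzoate F5 with the same orientation. Iododestannylation (I2, CH2Cl2, 0 °C) gives methyl 3-iodo-2-[3-(methoxymethoxy)-4-(3-methylbut-2-en-1-yl)phenoxy]-5-methylbenzoate F6. Miyaura borylation (B2pin2, PdCl2(dppf), KOAc, dioxane, 80 °C) returns to 21.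

3. Step 13 (lithiation–carboxylation). Deprotonation at the benzylic/allylic CH2 of the prenyl group or at the silyloxymethyl group, or silyl migration, may compete with lithiation at ring A C1. The fallback sets out from 21 and comes back at the target 28; it uses no organolithium, and boron masks C2' so that only the ring A phenol reacts.
   - HCl in MeOH at rt removes the MOM group to give methyl 2-[3-hydroxy-4-(3-methylbut-2-en-1-yl)phenoxy]-5-methyl-3-(4,4,5,5-tetramethyl-1,3,2-dioxaborolan-2-yl)benzoate F7.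
   - Magnesium-mediated ortho-formylation (MgCl2, Et3N, paraformaldehyde, MeCN, reflux) is specific for the position ortho to the phenol, and C1 is the only free one. It should give methyl 2-[2-formyl-3-hydroxy-4-(3-methylbut-2-en-1-yl)phenoxy]-5-methyl-3-(4,4,5,5-tetramethyl-1,3,2-dioxaborolan-2-yl)benzoate F8.
   - Pinnick oxidation (NaClO2, NaH2PO4, excess 2-methylbut-2-ene, t-BuOH/H2O) gives 2-hydroxy-6-[2-(methoxycarbonyl)-4-methyl-6-(4,4,5,5-tetramethyl-1,3,2-dioxaborolan-2-yl)phenoxy]-3-(3-methylbut-2-en-1-yl)benzoic acid F9.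
   - NaBO3·4H2O in THF/H2O gives 2-hydroxy-6-[2-hydroxy-6-(methoxycarbonyl)-4-methylphenoxy]-3-(3-methylbut-2-en-1-yl)benzoic acid F10.
   - LiBH4 in THF (rt → 50 °C) reduces the methyl ester but not the lithium carboxylate, and acidic work-up gives 28.

Further compounds
F1 | step 9 | methyl 3-bromo-2-fluoro-5-methylbenzoate | COC(=O)c1cc(C)cc(Br)c1F
F2 | step 9 | methyl 3-bromo-2-[3-(methoxymethoxy)-4-(3-methylbut-2-en-1-yl)phenoxy]-5-methylbenzoate | COC(=O)c1cc(C)cc(Br)c1Oc1ccc(CC=C(C)C)c(OCOC)c1
F3 | step 6 | tributyl{[3-(methoxymethoxy)-4-(3-methylbut-2-en-1-yl)phenoxy]ethynyl}stannane | CCCC[Sn](CCCC)(CCCC)C#COc1ccc(CC=C(C)C)c(OCOC)c1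
F4 | step 6 | methyl 5-[3-(methoxymethoxy)-4-(3-methylbut-2-en-1-yl)phenoxy]-7-methyl-3-oxo-6-(tributylstannyl)-2-oxabicyclo[2.2.2]octa-5,7-diene-4-carboxylate (racemic, not isolated) | COC(=O)C12C=C(C)C(OC1=O)C([Sn](CCCC)(CCCC)CCCC)=C2Oc1ccc(CC=C(C)C)c(OCOC)c1
F5 | step 6 | methyl 2-[3-(methoxymethoxy)-4-(3-methylbut-2-en-1-yl)phenoxy]-5-methyl-3-(tributylstannyl)benzoate | COC(=O)c1cc(C)cc([Sn](CCCC)(CCCC)CCCC)c1Oc1ccc(CC=C(C)C)c(OCOC)c1
F6 | step 6 | methyl 3-iodo-2-[3-(methoxymethoxy)-4-(3-methylbut-2-en-1-yl)phenoxy]-5-methylbenzoate | COC(=O)c1cc(C)cc(I)c1Oc1ccc(CC=C(C)C)c(OCOC)c1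
F7 | step 13 | methyl 2-[3-hydroxy-4-(3-methylbut-2-en-1-yl)phenoxy]-5-methyl-3-(4,4,5,5-tetramethyl-1,3,2-dioxaborolan-2-yl)benzoate | COC(=O)c1cc(C)cc(B2OC(C)(C)C(C)(C)O2)c1Oc1ccc(CC=C(C)C)c(O)c1
F8 | step 13 | methyl 2-[2-formyl-3-hydroxy-4-(3-methylbut-2-en-1-yl)phenoxy]-5-methyl-3-(4,4,5,5-tetramethyl-1,3,2-dioxaborolan-2-yl)benzoate | COC(=O)c1cc(C)cc(B2OC(C)(C)C(C)(C)O2)c1Oc1ccc(CC=C(C)C)c(O)c1C=O
F9 | step 13 | 2-hydroxy-6-[2-(methoxycarbonyl)-4-methyl-6-(4,4,5,5-tetramethyl-1,3,2-dioxaborolan-2-yl)phenoxy]-3-(3-methylbut-2-en-1-yl)benzoic acid | COC(=O)c1cc(C)cc(B2OC(C)(C)C(C)(C)O2)c1Oc1ccc(CC=C(C)C)c(O)c1C(=O)O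
F10 | step 13 | 2-hydroxy-6-[2-hydroxy-6-(methoxycarbonyl)-4-methylphenoxy]-3-(3-methylbut-2-en-1-yl)benzoic acid | COC(=O)c1cc(C)cc(O)c1Oc1ccc(CC=C(C)C)c(O)c1C(=O)O
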